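**Plan**

- Retrosynthesis: after the silyl and benzyl groups are removed, the B5–C(=O) bond of the propanoyl group is cut. Ring B is then cut at B3–B4, B1–B2 and B4–B5 into a ring A-substituted 3-benzyloxycyclobutenone (its C1, C2, C3, C4 become B4, B1, B6, B5) and 1-(triisopropylsiloxy)propyne (B3 with its methyl, B2 with its oxygen).
- Enabling feature: ring B is a phloroglucinol whose methyl carbon B3 lies between the oxygens on B2 and B4, whose B1 carries the bridging CH2 and whose B5 can be left as the only C–H. A 2-alkyl-3-alkoxycyclobutenone and a methyl ynol ether deliver exactly this pattern, with the three oxygens differentiated as OH, OSi and OBn.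
- The cyclobutenone is cut at its enol ether oxygen and at the C2–CH2 bond, giving cyclobutane-1,3-dione and the dibenzylated formyl derivative of aspidinol. That aldehyde comes from 2-methylphloroglucinol, butanoyl chloride and a formyl carbon.
- Forward: ring A is fully substituted first (acylation, O-methylation, formylation, benzylation). The bridge carbon is joined to the four-membered ring by reductive alkylation, ring B is closed by benzannulation, and propanoylation at B5, desilylation and hydrogenolysis finish the route.
- Stereochemistry: the target has no stereocentre. The one stereogenic carbon that appears in the annulation cascade is racemic and is lost on aromatisation.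

Key step: step 9

Assumption: ring A is the butanoyl ring, whose six carbons carry in order butanoyl, OH, methyl, OMe, the bridge CH2 and OH; ring B is the propanoyl ring, numbered B1 (CH2), B2 (OH), B3 (Me), B4 (OH), B5 (propanoyl), B6 (OH). 3-Ethoxycyclobut-2-en-1-one, dichloromethyl methyl ether and the Hantzsch ester are taken as purchasable.

**Route**

Step 1
Reactants: 1 2-methylphloroglucinol; 2 butanoyl chloride
Product: 3 1-(2,4,6-trihydroxy-3-methylphenyl)butan-1-one
Conditions: AlCl3, PhNO2, rt→50 °C; aq HCl work-up
Reagents that add atoms: none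
Why: Friedel–Crafts C-acylation of a phloroglucinol, in which the two open ring carbons of 1 are equivalent by symmetry and the first acyl group deactivates the ring towards a second acylation.

Step 2
Reactants: 3 1-(2,4,6-trihydroxy-3-methylphenyl)butan-1-one
Product: 4 aspidinol [1-(2,6-dihydroxy-4-methoxy-3-methylphenyl)butan-1-one]
Conditions: Me2SO4 (1.0 equiv), K2CO3, acetone, reflux
Reagents that add atoms: dimethyl sulfate, COS(=O)(=O)OC
Why: Williamson O-methylation with limiting reagent, selective for the hydroxyl para to the ketone because it is the most acidic one and the only one that cannot hydrogen-bond to the carbonyl, as is usual for 2,4,6-trihydroxyaryl ketones.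

Step 3
Reactants: 4 aspidinol
Product: 6 3-butanoyl-2,4-dihydroxy-6-methoxy-5-methylbenzaldehyde, via chloro(methoxy)methyl arene 5 (not isolated)
Conditions: Cl2CHOMe, TiCl4, CH2Cl2, 0 °C; then H2O
Reagents that add atoms: dichloromethyl methyl ether, COC(Cl)Cl; water, O
Why: Rieche formylation (electrophilic aromatic substitution by the TiCl4-activated dichloromethyl ether, then hydrolysis of chloro ether 5) at the one unsubstituted carbon of ring A, which is flanked by two oxygen-bearing carbons.

Step 4
Reactants: 6 3-butanoyl-2,4-dihydroxy-6-methoxy-5-methylbenzaldehyde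
Product: 7 2,4-bis(benzyloxy)-3-butanoyl-6-methoxy-5-methylbenzaldehyde
Conditions: BnBr, K2CO3, DMF, 60 °C
Reagents that add atoms: benzyl bromide, BrCc1ccccc1
Why: Williamson O-benzylation of both chelated phenols in a polar aprotic solvent, where O-alkylation of the phenoxides dominates over dearomatising C-alkylation and the methyl ether, ketone and aldehyde are inert.

Step 5
Reactants: 8 3-ethoxycyclobut-2-en-1-one
Product: 9 cyclobutane-1,3-dione (enol form 3-hydroxycyclobut-2-en-1-one)
Conditions: 1 M aq HCl, rt
Reagents that add atoms: water, O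
Why: Acid hydrolysis of a vinylogous ester (addition of water at C3 and loss of ethanol) should give the strongly acidic dione, which is used at once because it self-condenses on storage.

Step 6
Reactants: 7 2,4-bis(benzyloxy)-3-butanoyl-6-methoxy-5-methylbenzaldehyde; 9 cyclobutane-1,3-dione
Product: 11 2-[2,4-bis(benzyloxy)-3-butanoyl-6-methoxy-5-methylbenzyl]-3-hydroxycyclobut-2-en-1-one, via benzylidenecyclobutanedione 10 (not isolated)
Conditions: Hantzsch ester (diethyl 2,6-dimethyl-1,4-dihydropyridine-3,5-dicarboxylate), L-proline (cat.), CH2Cl2, rt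
Reagents that add atoms: none
Why: Three-component reductive alkylation of a cyclic 1,3-dione, in which amine-catalysed Knoevenagel condensation gives the electrophilic benzylidene dione 10 that takes up hydride from the Hantzsch ester at the benzylic carbon, so the CH2–C2 bond forms without the O-alkylation that troubles halide alkylation of such acidic diones and without touching the shielded aryl ketone.

Step 7
Reactants: 11 2-[2,4-bis(benzyloxy)-3-butanoyl-6-methoxy-5-methylbenzyl]-3-hydroxycyclobut-2-en-1-one
Product: 12 3-(benzyloxy)-2-[2,4-bis(benzyloxy)-3-butanoyl-6-methoxy-5-methylbenzyl]cyclobut-2-en-1-one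
Conditions: BnOH, PPh3, DIAD, THF, 0 °C→rt
Reagents that add atoms: benzyl alcohol, OCc1ccccc1
Why: Mitsunobu etherification, in which the acidic enol of 11 is the pronucleophile and reacts at oxygen with the activated benzyl alcohol; the two carbonyls of the 2-substituted dione are equivalent, so a single enol ether should result.

Step 8
Reactants: 13 ethyl acetate
Product: 16 1-(triisopropylsiloxy)propyne, via lithium dibromoenolate 14 (not isolated), via lithium propynolate 15 (not isolated)
Conditions: CH2Br2, lithium 2,2,6,6-tetramethylpiperidide (LiTMP, 2 equiv), THF, −78 °C; n-BuLi, −78 °C→rt; TIPSCl, −78 °C→rt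
Reagents that add atoms: dibromomethane, BrCBr; chlorotriisopropylsilane, CC(C)[Si](Cl)(C(C)C)C(C)C
Why: Kowalski ester homologation, in which dibromomethyllithium adds to the ester, the dibromo enolate 14 undergoes bromine–lithium exchange and 1,2-shift to ynolate 15, and the bulky silyl chloride traps the ynolate at oxygen and not at carbon.

Step 9
Reactants: 12 3-(benzyloxy)-2-[2,4-bis(benzyloxy)-3-butanoyl-6-methoxy-5-methylbenzyl]cyclobut-2-en-1-one; 16 1-(triisopropylsiloxy)propyne
Product: 21 1-[2,6-bis(benzyloxy)-3-{[6-(benzyloxy)-4-hydroxy-3-methyl-2-(triisopropylsilyloxy)phenyl]methyl}-4-methoxy-5-methylphenyl]butan-1-one, via vinylketene 17 (not isolated), via vinylcyclobutenone 18 (not isolated), via dienylketene 19 (not isolated), via cyclohexadienone 20 (not isolated)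
Conditions: 16 (2 equiv), PhMe, 80 °C→110 °C
Reagents that add atoms: none
Why: Heating opens cyclobutenone 12 by four-electron electrocyclic ring opening to vinylketene 17, whose ketene carbon is attacked by the nucleophilic methyl-bearing carbon of ynol ether 16 in a regioselective (2+2) cycloaddition that makes B3–B4 and B1–B2 and gives the 4-vinylcyclobutenone 18. A second four-electron opening gives dienylketene 19, and ring B then closes by a thermal six-electron disrotatory electrocyclisation that forms B4–B5, after which dienone 20 tautomerises to the phenol. The closest known reaction type is the Danheiser benzannulation of cyclobutenones with siloxyalkynes to resorcinol monosilyl ethers, for which 3-alkoxy- and 2-alkylcyclobutenones are established partners. No stereocentre remains in the product, since the quaternary carbon of 18 is racemic and becomes B1 of the arene. The selectivity needed is the orientation of the (2+2) step, which is fixed by the polarisation of the siloxyalkyne, so that the methyl lands at B3 between the new hydroxyl on B4 and the siloxy group on B2, the ring A methylene at B1 and the benzyloxy group at B6, with B5 left as the only C–H. Ring A has no free hydroxyl and no ring C–H that could trap the ketenes, and the excess of 16 should outrun acylation of the product phenol by 17.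

Step 10
Reactants: 21 ring B phenol; 22 propanoic anhydride
Product: 23 1-[2,6-bis(benzyloxy)-3-{[6-(benzyloxy)-4-hydroxy-3-methyl-5-propanoyl-2-(triisopropylsilyloxy)phenyl]methyl}-4-methoxy-5-methylphenyl]butan-1-one
Conditions: BF3·OEt2, CH2Cl2, 0 °C→rt
Reagents that add atoms: none
Why: Friedel–Crafts acylation (directly or through the B4 propanoate and its Fries shift) at B5, the only open position on the two phloroglucinol rings, which lies ortho to the free hydroxyl and to the benzyloxy group and para to the siloxy group, so a mild Lewis acid at low temperature should suffice while the fully substituted ring A stays untouched.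

Step 11
Reactants: 23 propanoylated silyl ether
Product: 24 1-[2,6-bis(benzyloxy)-3-{[6-(benzyloxy)-2,4-dihydroxy-3-methyl-5-propanoylphenyl]methyl}-4-methoxy-5-methylphenyl]butan-1-one
Conditions: Bu4NF (TBAF), AcOH, THF, 0 °C
Reagents that add atoms: none
Why: Fluoride cleavage of the aryl silyl ether, buffered with acetic acid so that no free phenoxide next to the methylene bridge can start bridge scrambling, with benzyl ethers and ketones inert.

Step 12
Reactants: 24 tribenzyl ether
Product: 25 CNP0248731.0 (1-[3-(3-butanoyl-2,4-dihydroxy-6-methoxy-5-methylbenzyl)-2,4,6-trihydroxy-5-methylphenyl]propan-1-one)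
Conditions: H2 (1 atm), Pd/C, EtOAc, rt
Reagents that add atoms: none
Why: Hydrogenolysis of the three benzyl aryl ethers over palladium on carbon at ambient pressure, neutral conditions under which the hydrogen-bonded, di-ortho-substituted aryl ketones and the methylene bridge should be neither reduced nor scrambled.

**Compound list**

1 | 2-methylphloroglucinol | Cc1c(O)cc(O)cc1O | starting material
2 | butanoyl chloride | CCCC(Cl)=O | starting material
3 | 1-(2,4,6-trihydroxy-3-methylphenyl)butan-1-one | CCCC(=O)c1c(O)c(C)c(O)cc1O | intermediate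
4 | aspidinol [1-(2,6-dihydroxy-4-methoxy-3-methylphenyl)butan-1-one] | CCCC(=O)c1c(O)c(C)c(OC)cc1O | intermediate
5 | 1-{3-[chloro(methoxy)methyl]-2,6-dihydroxy-4-methoxy-5-methylphenyl}butan-1-one (racemic, not isolated) | CCCC(=O)c1c(O)c(C)c(OC)c(C(Cl)OC)c1O | intermediate
6 | 3-butanoyl-2,4-dihydroxy-6-methoxy-5-methylbenzaldehyde | CCCC(=O)c1c(O)c(C)c(OC)c(C=O)c1O | intermediate
7 | 2,4-bis(benzyloxy)-3-butanoyl-6-methoxy-5-methylbenzaldehyde | CCCC(=O)c1c(OCc2ccccc2)c(C)c(OC)c(C=O)c1OCc1ccccc1 | intermediate
8 | 3-ethoxycyclobut-2-en-1-one | CCOC1=CC(=O)C1 | starting material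
9 | cyclobutane-1,3-dione | O=C1CC(=O)C1 | intermediate
10 | 2-[2,4-bis(benzyloxy)-3-butanoyl-6-methoxy-5-methylbenzylidene]cyclobutane-1,3-dione (not isolated) | CCCC(=O)c1c(OCc2ccccc2)c(C)c(OC)c(C=C2C(=O)CC2=O)c1OCc1ccccc1 | intermediate
11 | 2-[2,4-bis(benzyloxy)-3-butanoyl-6-methoxy-5-methylbenzyl]-3-hydroxycyclobut-2-en-1-one | CCCC(=O)c1c(OCc2ccccc2)c(C)c(OC)c(CC2=C(O)CC2=O)c1OCc1ccccc1 | intermediate
12 | 3-(benzyloxy)-2-[2,4-bis(benzyloxy)-3-butanoyl-6-methoxy-5-methylbenzyl]cyclobut-2-en-1-one | CCCC(=O)c1c(OCc2ccccc2)c(C)c(OC)c(CC2=C(OCc3ccccc3)CC2=O)c1OCc1ccccc1 | intermediate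
13 | ethyl acetate | CCOC(C)=O | starting material
14 | lithium 1,1-dibromoprop-1-en-2-olate (not isolated) | CC([O-])=C(Br)Br.[Li+] | intermediate
15 | lithium prop-1-yn-1-olate (not isolated) | CC#C[O-].[Li+] | intermediate
16 | 1-(triisopropylsiloxy)propyne [triisopropyl(prop-1-yn-1-yloxy)silane] | CC#CO[Si](C(C)C)(C(C)C)C(C)C | intermediate
17 | vinylketene: 2-(ring A benzyl)-3-(benzyloxy)buta-1,3-dien-1-one (not isolated) | CCCC(=O)c1c(OCc2ccccc2)c(C)c(OC)c(CC(=C=O)C(=C)OCc2ccccc2)c1OCc1ccccc1 | intermediate
18 | 4-(ring A benzyl)-4-[1-(benzyloxy)vinyl]-2-methyl-3-(triisopropylsilyloxy)cyclobut-2-en-1-one (racemic, not isolated) | CCCC(=O)c1c(OCc2ccccc2)c(C)c(OC)c(CC2(C(=C)OCc3ccccc3)C(=O)C(C)=C2O[Si](C(C)C)(C(C)C)C(C)C)c1OCc1ccccc1 | intermediate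
19 | dienylketene: 4-(ring A benzyl)-5-(benzyloxy)-2-methyl-3-(triisopropylsilyloxy)hexa-1,3,5-trien-1-one, vinyl ether arm cis to the ketene arm (not isolated) | CCCC(=O)c1c(OCc2ccccc2)c(C)c(OC)c(C/C(C(=C)OCc2ccccc2)=C(\O[Si](C(C)C)(C(C)C)C(C)C)C(C)=C=O)c1OCc1ccccc1 | intermediate
20 | 4-(ring A benzyl)-5-(benzyloxy)-2-methyl-3-(triisopropylsilyloxy)cyclohexa-2,4-dien-1-one (not isolated) | CCCC(=O)c1c(OCc2ccccc2)c(C)c(OC)c(CC2=C(OCc3ccccc3)CC(=O)C(C)=C2O[Si](C(C)C)(C(C)C)C(C)C)c1OCc1ccccc1 | intermediate
21 | 1-[2,6-bis(benzyloxy)-3-{[6-(benzyloxy)-4-hydroxy-3-methyl-2-(triisopropylsilyloxy)phenyl]methyl}-4-methoxy-5-methylphenyl]butan-1-one | CCCC(=O)c1c(OCc2ccccc2)c(C)c(OC)c(Cc2c(O[Si](C(C)C)(C(C)C)C(C)C)c(C)c(O)cc2OCc2ccccc2)c1OCc1ccccc1 | intermediate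
22 | propanoic anhydride | CCC(=O)OC(=O)CC | starting material
23 | 1-[2,6-bis(benzyloxy)-3-{[6-(benzyloxy)-4-hydroxy-3-methyl-5-propanoyl-2-(triisopropylsilyloxy)phenyl]methyl}-4-methoxy-5-methylphenyl]butan-1-one | CCCC(=O)c1c(OCc2ccccc2)c(C)c(OC)c(Cc2c(O[Si](C(C)C)(C(C)C)C(C)C)c(C)c(O)c(C(=O)CC)c2OCc2ccccc2)c1OCc1ccccc1 | intermediate
24 | 1-[2,6-bis(benzyloxy)-3-{[6-(benzyloxy)-2,4-dihydroxy-3-methyl-5-propanoylphenyl]methyl}-4-methoxy-5-methylphenyl]butan-1-one | CCCC(=O)c1c(OCc2ccccc2)c(C)c(OC)c(Cc2c(O)c(C)c(O)c(C(=O)CC)c2OCc2ccccc2)c1OCc1ccccc1 | intermediate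
25 | CNP0248731.0 (1-[3-(3-butanoyl-2,4-dihydroxy-6-methoxy-5-methylbenzyl)-2,4,6-trihydroxy-5-methylphenyl]propan-1-one) | CCCC(=O)c1c(O)c(C)c(OC)c(Cc2c(O)c(C)c(O)c(C(=O)CC)c2O)c1O | target

**Step count**

Total: 12 steps. Longest linear sequence: 10 steps (steps 1, 2, 3, 4, 6, 7, 9, 10, 11, 12, from 2-methylphloroglucinol); steps 5 and 8 are side branches.

**Steps most likely to fail**

Step 6. The Knoevenagel condensation at the di-ortho-substituted aldehyde may stall. Meanwhile the strained dione may be used up by self-condensation or by enaminone formation with the amine catalyst. Fallback, setting out from 7: NaBH4 (MeOH–THF, 0 °C) should reduce the aldehyde in preference to the shielded ketone and give the benzylic alcohol 1-[2,6-bis(benzyloxy)-3-(hydroxymethyl)-4-methoxy-5-methylphenyl]butan-1-one F1. Treating F1 with the enol of 9 and a catalytic acid (Bi(OTf)3 or p-TsOH, MeCN, rt) should then effect dehydrative benzylation through the benzylic cation, which two ortho and one para alkoxy groups stabilise. O-alkylation is reversible under acid, so the C-benzylated dione should accumulate, and the route is rejoined at 11.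

Step 9. The 2-substituted vinylketene may add only slowly to the ynol ether. Thermal 1,3-silyl shift of the siloxyalkyne to a silylketene, ketene dimerisation and acylation of the product phenol could then take over. Fallback, setting out from 4 and 1: ring B is brought in preformed. A Mannich reaction of 4 (Me2NH, aq CH2O, EtOH, rt) at its only open ring carbon should give 1-{3-[(dimethylamino)methyl]-2,6-dihydroxy-4-methoxy-5-methylphenyl}butan-1-one F2. Acylation of 1 with propanoyl chloride under the conditions of step 1 should give 1-(2,4,6-trihydroxy-3-methylphenyl)propan-1-one F3. Warming F2 with F3 in dioxane should release the ortho-quinone methide of ring A, which the one open ring carbon of F3 captures, and the route is rejoined directly at 25. This is the classical assembly of methylene-bridged acylphloroglucinols; its cost is possible exchange of the bridge, giving symmetrical dimers.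

Step 10. The Lewis acid may strip benzyl or silyl ethers and let the freed benzyl cation alkylate B5. Ipso-protonation at B1 may also cleave the diarylmethane bridge before acylation deactivates ring B. Fallback, setting out from 21: Vilsmeier–Haack formylation (POCl3, DMF, 0 °C→rt; aq NaOAc) should put the one-carbon unit on B5 and give 2-(benzyloxy)-3-{[2,4-bis(benzyloxy)-3-butanoyl-6-methoxy-5-methylphenyl]methyl}-6-hydroxy-5-methyl-4-(triisopropylsilyloxy)benzaldehyde F4. EtMgBr (excess, THF, −78 °C; the first equivalent is spent on the phenol, and the ring A ketone is shielded by its two ortho substituents) should add to the aldehyde to give the racemic carbinol 1-[2,6-bis(benzyloxy)-3-{[6-(benzyloxy)-4-hydroxy-5-(1-hydroxypropyl)-3-methyl-2-(triisopropylsilyloxy)phenyl]methyl}-4-methoxy-5-methylphenyl]butan-1-one F5. Oxidation of the benzylic alcohol with MnO2 (CH2Cl2, rt) rejoins the route at 23.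

**Further compounds**

F1 | step 6 | 1-[2,6-bis(benzyloxy)-3-(hydroxymethyl)-4-methoxy-5-methylphenyl]butan-1-one | CCCC(=O)c1c(OCc2ccccc2)c(C)c(OC)c(CO)c1OCc1ccccc1
F2 | step 9 | 1-{3-[(dimethylamino)methyl]-2,6-dihydroxy-4-methoxy-5-methylphenyl}butan-1-one | CCCC(=O)c1c(O)c(C)c(OC)c(CN(C)C)c1O
F3 | step 9 | 1-(2,4,6-trihydroxy-3-methylphenyl)propan-1-one | CCC(=O)c1c(O)c(C)c(O)cc1O
F4 | step 10 | 2-(benzyloxy)-3-{[2,4-bis(benzyloxy)-3-butanoyl-6-methoxy-5-methylphenyl]methyl}-6-hydroxy-5-methyl-4-(triisopropylsilyloxy)benzaldehyde | CCCC(=O)c1c(OCc2ccccc2)c(C)c(OC)c(Cc2c(O[Si](C(C)C)(C(C)C)C(C)C)c(C)c(O)c(C=O)c2OCc2ccccc2)c1OCc1ccccc1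
F5 | step 10 | 1-[2,6-bis(benzyloxy)-3-{[6-(benzyloxy)-4-hydroxy-5-(1-hydroxypropyl)-3-methyl-2-(triisopropylsilyloxy)phenyl]methyl}-4-methoxy-5-methylphenyl]butan-1-one (racemic) | CCCC(=O)c1c(OCc2ccccc2)c(C)c(OC)c(Cc2c(O[Si](C(C)C)(C(C)C)C(C)C)c(C)c(O)c(C(O)CC)c2OCc2ccccc2)c1OCc1ccccc1
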